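The C48 ester is cut at the C12–C13 single bond, the sp2–sp2 link between the C11=C12 alkene of the electron-poor 8-oxodienyl unit and methyl-bearing C13 of the hexaene. This gives two C24 halves with one ring each. One is a C12 dienylstannane holding the β ring (C3 carbinol), the C8 ketone and the finished C19 octenoate. The other is a C13 hexaenyl iodide holding the ε ring (C3′, C6′). A neutral Stille coupling joins both halves unprotected in the last step, with retention of every alkene geometry. The stannane arises from a Morita–Baylis–Hillman adduct by SN2′ Mitsunobu esterification, the iodide from three Wittig reactions.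

Key step: step 19

Assumption: positions follow carotenoid numbering (β ring C1–C6, chain C7–C15 and C15′–C7′, ε ring C1′–C6′, C19 = oxygenated carbon on C9, C20 = methyl on C13), and (4R,6R)-actinol and (R)-α-ionone are taken as purchasable single enantiomers.

Step 1
Reactants: 1 (4R,6R)-4-hydroxy-2,2,6-trimethylcyclohexanone (actinol)
Product: 2 (4R,6R)-4-(tert-butyldimethylsilyloxy)-2,2,6-trimethylcyclohexanone
Conditions: TBSCl, imidazole, DMF, rt
Reagents that add atoms: tert-butyldimethylsilyl chloride, CC(C)(C)[Si](C)(C)Cl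
Why: Routine silylation of an unhindered secondary alcohol; the carbinol carbon (later C3, R) comes from the chiral pool and is masked for the enolate, Grignard and Mitsunobu steps.

Step 2
Reactants: 2 silyl ether of actinol
Product: 4 (4R)-4-(tert-butyldimethylsilyloxy)-2,6,6-trimethylcyclohex-1-en-1-yl trifluoromethanesulfonate, via lithium enolate 3 (not isolated)
Conditions: LDA, THF, −78 °C; then PhNTf2, −78 °C to rt
Reagents that add atoms: N-phenylbis(trifluoromethanesulfonimide), O=S(=O)(N(c1ccccc1)S(=O)(=O)C(F)(F)F)C(F)(F)F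
Why: Enol triflate formation; the ketone has only one enolisable α-carbon (the other is quaternary), so the tetrasubstituted C5=C6 alkene forms regiospecifically, the methyl-bearing stereocentre is erased and C3 is untouched.

Step 3
Reactants: 4 enol triflate
Product: 5 2-[(4R)-4-(tert-butyldimethylsilyloxy)-2,6,6-trimethylcyclohex-1-en-1-yl]-N-methoxy-N-methylacetamide
Conditions: BrZnCH2C(O)N(OMe)Me (from the bromoamide, Zn dust, cat. TMSCl, THF), Pd2(dba)3, XPhos, THF, 60 °C
Reagents that add atoms: 2-bromo-N-methoxy-N-methylacetamide (used as its zinc reagent), BrCC(=O)N(C)OC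
Why: Negishi-type coupling of a Reformatsky reagent with an alkenyl triflate, a known route to β,γ-unsaturated carbonyl compounds; the bulky electron-rich phosphine helps insertion at hindered C6, the transferred CH2 group offers no β-hydride pathway, and the tetrasubstituted ring alkene has no drive to move into conjugation.

Step 4
Reactants: 5 Weinreb amide
Product: 6 1-[(4R)-4-(tert-butyldimethylsilyloxy)-2,6,6-trimethylcyclohex-1-en-1-yl]but-3-en-2-one
Conditions: vinylmagnesium bromide, THF, −20 to 0 °C; inverse quench into cold aq. KHSO4; used promptly (BHT)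
Reagents that add atoms: vinylmagnesium bromide, C=C[Mg]Br
Why: Weinreb ketone synthesis; the magnesium chelate stops the reaction after one addition, and the cold acidic quench protonates the released amine before it can add to the new vinyl ketone (C8 ketone, C9 and C19 now in place).

Step 5
Reactants: 7 prop-2-yn-1-ol
Product: 8 (E)-3-(tributylstannyl)prop-2-en-1-ol
Conditions: Bu3SnH, AIBN (cat.), neat, 80 °C; chromatography
Reagents that add atoms: tributyltin hydride, CCCC[SnH](CCCC)CCCC
Why: Radical hydrostannation of a terminal alkyne; reversible stannyl-radical addition at this temperature should favour the terminal E isomer, and the other isomers are removed on silica.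

Step 6
Reactants: 8 (E)-3-(tributylstannyl)prop-2-en-1-ol
Product: 9 (E)-3-(tributylstannyl)prop-2-enal
Conditions: MnO2, CH2Cl2, rt
Reagents that add atoms: none
Why: Neutral heterogeneous oxidation of an allylic alcohol, which leaves the C–Sn bond and the E geometry intact.

Step 7
Reactants: 6 vinyl ketone; 9 (E)-3-(tributylstannyl)prop-2-enal
Product: 10 (5E)-1-[(4R)-4-(tert-butyldimethylsilyloxy)-2,6,6-trimethylcyclohex-1-en-1-yl]-4-hydroxy-3-methylidene-6-(tributylstannyl)hex-5-en-2-one (both epimers at the carbinol carbon, carotenoid C10)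
Conditions: DABCO (cat.), excess 9, concentrated THF, 0 °C to rt, slow addition of 6
Reagents that add atoms: none
Why: Morita–Baylis–Hillman reaction; DABCO adds to the vinyl ketone, the zwitterionic enolate attacks the aldehyde 1,2 to form C9–C10 and the amine is expelled, while slow addition of 6 into excess aldehyde suppresses self-dimerisation; the new C10 centre is uncontrolled and is erased in step 8.

Step 8
Reactants: 10 Morita–Baylis–Hillman alcohol; 11 (E)-oct-2-enoic acid
Product: 12 (2E,4E)-2-{[(4R)-4-(tert-butyldimethylsilyloxy)-2,6,6-trimethylcyclohex-1-en-1-yl]acetyl}-5-(tributylstannyl)penta-2,4-dien-1-yl (E)-oct-2-enoate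
Conditions: PPh3, DIAD (betaine preformed), THF, −20 to 0 °C
Reagents that add atoms: none
Why: SN2′ Mitsunobu esterification, known for Morita–Baylis–Hillman alcohols; the carboxylate attacks the C19 methylene (β-carbon of the enone) as the activated C10 oxygen leaves, allylic 1,3-strain places C11 trans to the C8 acyl group (9E), and any ester formed directly at C10 should drain to the same conjugated dienone by a 1,3-acyloxy shift.

Step 9
Reactants: 12 silyl-protected stannane
Product: 13 (2E,4E)-2-{[(4R)-4-hydroxy-2,6,6-trimethylcyclohex-1-en-1-yl]acetyl}-5-(tributylstannyl)penta-2,4-dien-1-yl (E)-oct-2-enoate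
Conditions: Et3N·3HF, MeCN/THF, rt
Reagents that add atoms: none
Why: Fluoride-driven desilylation in a nearly neutral medium, which should spare the allylic ester, the acidic C7 methylene and the electron-poor (hence slowly protonated) dienylstannane.

Step 10
Reactants: 14 (R)-α-ionone
Product: 15 (4E)-3-methyl-5-[(1R)-2,6,6-trimethylcyclohex-2-en-1-yl]penta-1,4-dien-3-ol (both epimers at the tertiary carbinol, C9′)
Conditions: vinylmagnesium bromide, THF, −20 to 0 °C
Reagents that add atoms: vinylmagnesium bromide, C=C[Mg]Br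
Why: Fast 1,2-Grignard addition to the methyl enone, as in the technical vinyl-ionol preparation; it outruns γ-deprotonation so C6′ (R, from the starting material) is kept, and the uncontrolled C9′ centre is erased in step 13.

Step 11
Reactants: 15 vinyl-α-ionol
Product: 16 (4R)-4-[(1E)-3-hydroxy-3-methylpenta-1,4-dien-1-yl]-3,5,5-trimethylcyclohex-2-en-1-one (C9′ epimers)
Conditions: Rh2(cap)4 (dirhodium tetracaprolactamate, cat.), t-BuOOH (70 % aq.), 1,2-dichloroethane, 40 °C, no base
Reagents that add atoms: tert-butyl hydroperoxide, CC(C)(C)OO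
Why: Dirhodium-catalysed allylic C–H oxidation through tert-butylperoxy radicals; the ring C3′ methylene is the only unhindered secondary allylic site (C6′–H is shielded by the C1′ gem-dimethyl and C5′ methyl groups, and the tertiary carbinol has no oxidisable C–H), and the base-free medium protects C6′ from epimerisation.

Step 12
Reactants: 16 ring enone
Product: 17 (1R,4R)-4-[(1E)-3-hydroxy-3-methylpenta-1,4-dien-1-yl]-3,5,5-trimethylcyclohex-2-en-1-ol (C9′ epimers)
Conditions: (S)-Me-CBS oxazaborolidine, catecholborane, toluene, −78 °C; aqueous work-up; chromatography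
Reagents that add atoms: none
Why: Corey–Bakshi–Shibata reduction; with the alkenyl side as the large group the (S)-catalyst should give the 3′R carbinol, and with the C6′ chain pseudoaxial this is also the face anti to the axial C1′ methyl, so reagent and substrate control should reinforce each other towards the 3′,6′-trans diol, while catecholborane at low temperature spares the alkenes.

Step 13
Reactants: 17 diol
Product: 18 {(2E,4E)-5-[(1R,4R)-4-hydroxy-2,6,6-trimethylcyclohex-2-en-1-yl]-3-methylpenta-2,4-dien-1-yl}triphenylphosphonium bromide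
Conditions: PPh3·HBr (1 equiv), CH2Cl2, 0 °C to rt; crystallisation
Reagents that add atoms: triphenylphosphine hydrobromide, [Br-].c1ccccc1[PH+](c1ccccc1)c1ccccc1
Why: Allylic phosphonium salt formation with transposition; the doubly allylic tertiary carbinol ionises far more easily than the secondary ring carbinol (so C3′ is retained), PPh3 captures the pentadienyl cation at its unhindered terminus C11′, and the 9′E salt should be purified by crystallisation.

Step 14
Reactants: 19 but-2-yn-1-ol
Product: 21 (E)-3-iodobut-2-en-1-ol, via bis-zirconated alkenylzirconocene 20 (not isolated)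
Conditions: Cp2Zr(H)Cl (2.3 equiv), THF, rt, dark; then I2, −78 to 0 °C
Reagents that add atoms: iodine, II
Why: Hydrozirconation–iodination; syn addition followed by equilibration with excess Schwartz reagent places zirconium on the less hindered methyl-bearing alkyne carbon (C13), and iodinolysis with retention gives iodine trans to the chain (the later 13E geometry).

Step 15
Reactants: 21 (E)-3-iodobut-2-en-1-ol
Product: 22 (E)-3-iodobut-2-enal
Conditions: MnO2, CH2Cl2, rt, dark; used directly
Reagents that add atoms: none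
Why: Neutral allylic alcohol oxidation that avoids the acid or iodide catalysis which would isomerise the β-iodoenal.

Step 16
Reactants: 22 (E)-3-iodobut-2-enal
Product: 23 (2E,4E)-5-iodohexa-2,4-dienal
Conditions: Ph3P=CHCHO (1 equiv), toluene, 40 °C, dark
Reagents that add atoms: (triphenylphosphoranylidene)acetaldehyde, O=CC=P(c1ccccc1)(c1ccccc1)c1ccccc1
Why: E-selective Wittig olefination with a formyl-stabilised ylide; it forms C15=C15′ and delivers C14′ at the aldehyde level without redox steps, and one equivalent of ylide limits a second homologation.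

Step 17
Reactants: 23 (2E,4E)-5-iodohexa-2,4-dienal
Product: 24 (2E,4E,6E)-7-iodo-2-methylocta-2,4,6-trienal
Conditions: Ph3P=C(CH3)CHO, toluene, 60 °C, dark
Reagents that add atoms: 2-(triphenylphosphoranylidene)propanal, CC(C=O)=P(c1ccccc1)(c1ccccc1)c1ccccc1
Why: E-selective Wittig olefination with the α-methyl formyl-stabilised ylide; it forms C14′=C13′ with C20′ in place, and the α-branched product aldehyde (C12′) is too unreactive towards this ylide to homologate again.

Step 18
Reactants: 18 C15 phosphonium bromide; 24 C9 iodotrienal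
Product: 26 (1R,4R)-4-[(1E,3E,5E,7E,9E,11E)-12-iodo-3,7-dimethyltrideca-1,3,5,7,9,11-hexaen-1-yl]-3,5,5-trimethylcyclohex-2-en-1-ol, via phosphorus ylide 25 (not isolated)
Conditions: 1,2-epoxybutane/EtOH, 60 °C, argon, dark
Reagents that add atoms: none
Why: Wittig olefination under neutral epoxide conditions (bromide opens the epoxide and the alkoxide formed deprotonates the salt), so no free strong base meets the vinylogous acyl iodide or the free hydroxyl; the new C11′=C12′ alkene should end up E because the hindered Z isomer (C10′–H against C20′) equilibrates thermally or is removed by chromatography.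

Step 19
Reactants: 13 C12 dienylstannane (β-ring half); 26 C13 hexaenyl iodide (ε-ring half)
Product: 27 (3R,3′R,6′R)-3,3′-dihydroxy-8-oxo-7,8-dihydro-β,ε-caroten-19-yl (E)-oct-2-enoate (target)
Conditions: Pd2(dba)3, AsPh3, degassed NMP, rt, argon, dark
Reagents that add atoms: none
Why: Stille cross-coupling: zerovalent palladium inserts into the C13–I bond of 26 with retention, the C12 dienyl group of 13 passes from tin to palladium with retention, and reductive elimination forms the C12–C13 sp2–sp2 bond and completes the conjugated octaenone in one operation. The closest known reaction type is the alkenylstannane/alkenyl iodide coupling used for retinoid and carotenoid polyenes with a weakly donating ligand in a polar solvent at room temperature. No ring is closed and no stereocentre is created; C3, C3′ and C6′ are remote and untouched, and the 11E and 13E geometries are inherited from the two partners. The selectivity needed is insertion into the alkenyl C–I bond rather than ionisation of the C19 allylic ester, and it is secured by the much higher reactivity of the iodide at room temperature, the poor donor AsPh3 and the absence of any external nucleophile. The medium is neutral and base-free, so the acidic C7 methylene beside the C8 ketone, the unconjugated C5=C6 ring alkene, the octenoate and both free hydroxyls should survive, which is why no protecting group is carried into this step. Exclusion of light and oxygen limits E/Z scrambling of the product.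

Compound list
1 | (4R,6R)-4-hydroxy-2,2,6-trimethylcyclohexanone (actinol) | O=C1[C@H](C)C[C@@H](O)CC1(C)C | starting material
2 | (4R,6R)-4-(tert-butyldimethylsilyloxy)-2,2,6-trimethylcyclohexanone | O=C1[C@H](C)C[C@@H](O[Si](C)(C)C(C)(C)C)CC1(C)C | intermediate
3 | lithium enolate of 2 | [Li]OC1=C(C)C[C@@H](O[Si](C)(C)C(C)(C)C)CC1(C)C | intermediate
4 | (4R)-4-(tert-butyldimethylsilyloxy)-2,6,6-trimethylcyclohex-1-en-1-yl trifluoromethanesulfonate | FC(F)(F)S(=O)(=O)OC1=C(C)C[C@@H](O[Si](C)(C)C(C)(C)C)CC1(C)C | intermediate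
5 | 2-[(4R)-4-(tert-butyldimethylsilyloxy)-2,6,6-trimethylcyclohex-1-en-1-yl]-N-methoxy-N-methylacetamide | CON(C)C(=O)CC1=C(C)C[C@@H](O[Si](C)(C)C(C)(C)C)CC1(C)C | intermediate
6 | 1-[(4R)-4-(tert-butyldimethylsilyloxy)-2,6,6-trimethylcyclohex-1-en-1-yl]but-3-en-2-one | C=CC(=O)CC1=C(C)C[C@@H](O[Si](C)(C)C(C)(C)C)CC1(C)C | intermediate
7 | prop-2-yn-1-ol | C#CCO | starting material
8 | (E)-3-(tributylstannyl)prop-2-en-1-ol | OC/C=C/[Sn](CCCC)(CCCC)CCCC | intermediate
9 | (E)-3-(tributylstannyl)prop-2-enal | O=C/C=C/[Sn](CCCC)(CCCC)CCCC | intermediate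
10 | Morita–Baylis–Hillman alcohol, (5E)-1-[(4R)-4-(tert-butyldimethylsilyloxy)-2,6,6-trimethylcyclohex-1-en-1-yl]-4-hydroxy-3-methylidene-6-(tributylstannyl)hex-5-en-2-one, carbinol epimers | C=C(C(O)/C=C/[Sn](CCCC)(CCCC)CCCC)C(=O)CC1=C(C)C[C@@H](O[Si](C)(C)C(C)(C)C)CC1(C)C | intermediate
11 | (E)-oct-2-enoic acid | CCCCC/C=C/C(=O)O | starting material
12 | (2E,4E)-2-{[(4R)-4-(tert-butyldimethylsilyloxy)-2,6,6-trimethylcyclohex-1-en-1-yl]acetyl}-5-(tributylstannyl)penta-2,4-dien-1-yl (E)-oct-2-enoate | CCCCC/C=C/C(=O)OC/C(=C\C=C\[Sn](CCCC)(CCCC)CCCC)C(=O)CC1=C(C)C[C@@H](O[Si](C)(C)C(C)(C)C)CC1(C)C | intermediate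
13 | (2E,4E)-2-{[(4R)-4-hydroxy-2,6,6-trimethylcyclohex-1-en-1-yl]acetyl}-5-(tributylstannyl)penta-2,4-dien-1-yl (E)-oct-2-enoate | CCCCC/C=C/C(=O)OC/C(=C\C=C\[Sn](CCCC)(CCCC)CCCC)C(=O)CC1=C(C)C[C@@H](O)CC1(C)C | intermediate
14 | (R)-α-ionone | CC(=O)/C=C/[C@H]1C(C)=CCCC1(C)C | starting material
15 | (4E)-3-methyl-5-[(1R)-2,6,6-trimethylcyclohex-2-en-1-yl]penta-1,4-dien-3-ol, carbinol epimers | C=CC(C)(O)/C=C/[C@H]1C(C)=CCCC1(C)C | intermediate
16 | (4R)-4-[(1E)-3-hydroxy-3-methylpenta-1,4-dien-1-yl]-3,5,5-trimethylcyclohex-2-en-1-one, carbinol epimers | C=CC(C)(O)/C=C/[C@H]1C(C)=CC(=O)CC1(C)C | intermediate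
17 | (1R,4R)-4-[(1E)-3-hydroxy-3-methylpenta-1,4-dien-1-yl]-3,5,5-trimethylcyclohex-2-en-1-ol, tertiary carbinol epimers | C=CC(C)(O)/C=C/[C@H]1C(C)=C[C@H](O)CC1(C)C | intermediate
18 | {(2E,4E)-5-[(1R,4R)-4-hydroxy-2,6,6-trimethylcyclohex-2-en-1-yl]-3-methylpenta-2,4-dien-1-yl}triphenylphosphonium bromide | [Br-].c1ccccc1[P+](c1ccccc1)(c1ccccc1)C/C=C(C)/C=C/[C@H]1C(C)=C[C@H](O)CC1(C)C | intermediate
19 | but-2-yn-1-ol | CC#CCO | starting material
20 | O,C-bis(chlorozirconocene) derivative of (E)-but-2-en-1-ol (cyclopentadienyl rings drawn σ-bonded) | C/C(=C\CO[Zr](Cl)(C1C=CC=C1)C1C=CC=C1)[Zr](Cl)(C1C=CC=C1)C1C=CC=C1 | intermediate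
21 | (E)-3-iodobut-2-en-1-ol | I/C(C)=C/CO | intermediate
22 | (E)-3-iodobut-2-enal | I/C(C)=C/C=O | intermediate
23 | (2E,4E)-5-iodohexa-2,4-dienal | I/C(C)=C/C=C/C=O | intermediate
24 | (2E,4E,6E)-7-iodo-2-methylocta-2,4,6-trienal | I/C(C)=C/C=C/C=C(C)/C=O | intermediate
25 | ylide of 18 | c1ccccc1P(c1ccccc1)(c1ccccc1)=C/C=C(C)/C=C/[C@H]1C(C)=C[C@H](O)CC1(C)C | intermediate
26 | (1R,4R)-4-[(1E,3E,5E,7E,9E,11E)-12-iodo-3,7-dimethyltrideca-1,3,5,7,9,11-hexaen-1-yl]-3,5,5-trimethylcyclohex-2-en-1-ol | I/C(C)=C/C=C/C=C(C)/C=C/C=C(C)/C=C/[C@H]1C(C)=C[C@H](O)CC1(C)C | intermediate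
27 | (3R,3′R,6′R)-3,3′-dihydroxy-8-oxo-7,8-dihydro-β,ε-caroten-19-yl (E)-oct-2-enoate | CCCCC/C=C/C(=O)OC\C(=C/C=C/C(C)=C/C=C/C=C(C)/C=C/C=C(C)/C=C/[C@H]1C(C)=C[C@H](O)CC1(C)C)C(=O)CC1=C(C)C[C@@H](O)CC1(C)C | target

Total step count: 19.
Longest linear sequence: 8 steps (1, 2, 3, 4, 7, 8, 9, 19).

Steps most likely to fail

Step 7. The vinyl ketone may dimerise or oligomerise faster than its zwitterionic enolate adds to the weakly electrophilic stannyl enal. The fallback replaces amine catalysis by a preformed α-metallated enone. It sets out from 5: ethynylmagnesium bromide (THF, 0 °C) gives the terminal ynone F1. DIBAL-H with N-methylmorpholine N-oxide in THF then adds hydride in the 1,4 sense (vinylalumination) to give the α-(diisobutylalumino)vinyl ketone F2. F2 adds to aldehyde 9 in the same flask, and the route is rejoined at 10.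

Step 3. Insertion and zinc-to-palladium transfer may be too slow at the triflate carbon, which is flanked by a quaternary centre and a methyl-bearing alkene carbon, so that loss of the triflate or self-condensation of the zinc reagent takes over. The fallback builds C7–C8 by a Suzuki–Miyaura coupling, the coupling type best suited to such hindered ring triflates.
- It sets out from 4: (E)-2-ethoxyvinylboronic acid pinacol ester, Pd(OAc)2, SPhos and K3PO4 in THF/H2O give the ethoxydiene F3.
- Mild hydrolysis (oxalic acid, THF/H2O, 0 °C) with kinetic α-protonation gives the β,γ-unsaturated aldehyde F4.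
- Vinylmagnesium bromide gives the allylic alcohol F5.
- Dess–Martin periodinane oxidises F5, and the route is rejoined at 6.

Step 19. Tin-to-palladium transfer from the electron-poor dienylstannane may be slow. That would leave time for ionisation of the allylic ester, homocoupling and decay of the hexaenyl iodide. The fallback inverts the polarity of the same C12–C13 union, so that the electron-poor half is the fast-inserting electrophile and the electron-rich half the nucleophile.
- It sets out from 13 and 26.
- Iododestannylation of 13 (I2, CH2Cl2, 0 °C) gives the dienyl iodide F6.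
- Miyaura borylation of 26 (B2pin2, PdCl2(PPh3)2, PPh3, KOPh, toluene, 50 °C) gives the hexaenyl pinacol boronate F7.
- Suzuki–Miyaura coupling of F6 with F7 (Pd(OAc)2, SPhos, K3PO4, THF/H2O, rt, dark) rejoins the route at 27.

Further compounds
F1 | step 7 | 1-[(4R)-4-(tert-butyldimethylsilyloxy)-2,6,6-trimethylcyclohex-1-en-1-yl]but-3-yn-2-one | C#CC(=O)CC1=C(C)C[C@@H](O[Si](C)(C)C(C)(C)C)CC1(C)C
F2 | step 7 | 3-(diisobutylalumino)-1-[(4R)-4-(tert-butyldimethylsilyloxy)-2,6,6-trimethylcyclohex-1-en-1-yl]but-3-en-2-one | C=C([Al](CC(C)C)CC(C)C)C(=O)CC1=C(C)C[C@@H](O[Si](C)(C)C(C)(C)C)CC1(C)C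
F3 | step 3 | tert-butyl{[(1R)-4-[(E)-2-ethoxyethenyl]-3,5,5-trimethylcyclohex-3-en-1-yl]oxy}dimethylsilane | CCO/C=C/C1=C(C)C[C@@H](O[Si](C)(C)C(C)(C)C)CC1(C)C
F4 | step 3 | 2-[(4R)-4-(tert-butyldimethylsilyloxy)-2,6,6-trimethylcyclohex-1-en-1-yl]acetaldehyde | O=CCC1=C(C)C[C@@H](O[Si](C)(C)C(C)(C)C)CC1(C)C
F5 | step 3 | 1-[(4R)-4-(tert-butyldimethylsilyloxy)-2,6,6-trimethylcyclohex-1-en-1-yl]but-3-en-2-ol, carbinol epimers | C=CC(O)CC1=C(C)C[C@@H](O[Si](C)(C)C(C)(C)C)CC1(C)C
F6 | step 19 | (2E,4E)-2-{[(4R)-4-hydroxy-2,6,6-trimethylcyclohex-1-en-1-yl]acetyl}-5-iodopenta-2,4-dien-1-yl (E)-oct-2-enoate | CCCCC/C=C/C(=O)OC/C(=C\C=C\I)C(=O)CC1=C(C)C[C@@H](O)CC1(C)C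
F7 | step 19 | (1R,4R)-4-[(1E,3E,5E,7E,9E,11Z)-3,7-dimethyl-12-(4,4,5,5-tetramethyl-1,3,2-dioxaborolan-2-yl)trideca-1,3,5,7,9,11-hexaen-1-yl]-3,5,5-trimethylcyclohex-2-en-1-ol | CC1(C)OB(OC1(C)C)/C(C)=C/C=C/C=C(C)/C=C/C=C(C)/C=C/[C@H]1C(C)=C[C@H](O)CC1(C)C
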